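**Plan**

1. Numbering (biogenetic): ring A = C6–C10 (7-Me), ring B = C2–C6/C10–C12 (3-Me, C23H2= on C11), ring C = C1/C2/C12–C15, ring D = C14–C18 (15-Me, 16-OH, 18-iPr). Enabling feature: C11 lies between C10 and C12, the carbons that carry the C6–C10 and C2=C12 bonds; as a ketone it makes both nucleophilic. Without these two bonds, rings A–C are one 15-membered ring C1–C15 fused to ring D.
2. Retrosynthesis: C11=CH2 ⇒ C11=O; then C2=C12 (Horner–Wadsworth–Emmons) and C6–C10 (enolate SN2) are cut together ⇒ a 15-membered 12-phosphono-2,11-dione 6-tosylate.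
3. The macrocycle is cut at C8=C9 (ring-closing metathesis); the chain at C10–C11 (allyl Grignard), C6–C7 and C2–C3 (two crotylborations) and C5–C6 (hydroformylation); ring D at C13–C14 and C1–C15 (conjugate addition/allylation of 2-methylcyclopentenone).
4. Forward: ring D, chain growth from C2 to C8, closure of the 15-membered ring, then rings C and A (and with them ring B) in one pot, then methylenation and desilylation.
5. Stereochemistry: C14 from the conjugate-addition catalyst; C15 and C18 by addition anti to the neighbouring substituent; C16 by CBS reduction; C3, C7 and the C6 leaving group by reagent-controlled crotylboration; C6 by SN2 inversion; C10 by equilibration next to the C11 ketone.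

Key step: step 19

**Route**

Step 1
Reactants: 1 2-methylcyclopent-2-en-1-one; 2 [2-(1,3-dioxolan-2-yl)ethyl]magnesium bromide
Product: 4 (2R,3S)-3-[2-(1,3-dioxolan-2-yl)ethyl]-2-methyl-2-(prop-2-en-1-yl)cyclopentan-1-one, via magnesium enolate 3 (not isolated)
Conditions: Cu(OTf)2 (3 mol %), chiral imidazolinium NHC precursor (4 mol %, enantiomer giving the 3S adduct), Et2O, −30 °C; then allyl iodide, DMPU, −30 °C → rt
Reagents that add atoms: allyl iodide, C=CCI
Why: Copper-catalysed asymmetric conjugate addition of a Grignard reagent to an α-substituted cyclic enone with alkylation of the magnesium enolate (three-component coupling): the ligand sets C14, and allylation anti to the new side chain sets the trans quaternary centre C15.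

Step 2
Reactants: 4 cyclopentanone from step 1
Product: 5 (4S,5R)-4-[2-(1,3-dioxolan-2-yl)ethyl]-5-methyl-5-(prop-2-en-1-yl)cyclopent-2-en-1-one
Conditions: LDA, THF, −78 °C; then N-tert-butylbenzenesulfinimidoyl chloride, −78 °C
Reagents that add atoms: none
Why: Mukaiyama dehydrogenation (sulfenimidoylation of the enolate and syn-elimination), which can only give the C17=C18 enone because the other α-carbon is quaternary.

Step 3
Reactants: 5 cyclopentenone
Product: 6 (2R,3S,4S)-3-[2-(1,3-dioxolan-2-yl)ethyl]-2-methyl-4-(propan-2-yl)-2-(prop-2-en-1-yl)cyclopentan-1-one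
Conditions: i-PrMgCl, CuBr·SMe2 (20 mol %), THF, −78 → −30 °C; aq NH4Cl
Reagents that add atoms: isopropylmagnesium chloride, CC(C)[Mg]Cl
Why: Copper-catalysed 1,4-addition, in which the isopropyl group should add anti to the adjacent C14 side chain and so set C18.

Step 4
Reactants: 6 isopropyl ketone
Product: 7 (1R,2R,3S,4S)-3-[2-(1,3-dioxolan-2-yl)ethyl]-2-methyl-4-(propan-2-yl)-2-(prop-2-en-1-yl)cyclopentan-1-ol
Conditions: (S)-Me-CBS oxazaborolidine (20 mol %), catecholborane, toluene, −78 → −40 °C; MeOH, aq NaOH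
Reagents that add atoms: none
Why: Corey–Bakshi–Shibata reduction, in which the catalyst treats the quaternary C15 side as the large group and should deliver the 16R alcohol (OH cis to the C15 methyl) against the modest substrate bias, while catecholborane leaves the terminal alkene untouched.

Step 5
Reactants: 7 cyclopentanol
Product: 8 tert-butyldimethylsilyl ether of 7
Conditions: TBSOTf, 2,6-lutidine, CH2Cl2, 0 °C
Reagents that add atoms: tert-butyldimethylsilyl triflate, CC(C)(C)[Si](C)(C)OS(=O)(=O)C(F)(F)F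
Why: Silylation of the hindered secondary alcohol with the silyl triflate gives an ether that should last to the final step.

Step 6
Reactants: 8 silyl ether
Product: 9 C2 aldehyde (allyl group of 8 cut down to C15–CH2–CHO; 14S,15R,16R,18S)
Conditions: O3, CH2Cl2/MeOH, −78 °C; then PPh3
Reagents that add atoms: ozone, [O-][O+]=O
Why: Ozonolysis with reductive work-up cleaves the only alkene to the aldehyde without touching the acetal or the silyl ether.

Step 7
Reactants: 9 C2 aldehyde
Product: 10 (2R,3S)-anti-homoallylic alcohol (C15–CH2–CH(OH)–CH(CH3)–CH=CH2)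
Conditions: trans-2-butene, KOt-Bu, n-BuLi, THF, −78 → −45 °C; (−)-Ipc2BOMe, then BF3·OEt2, −78 °C; 9, −78 °C; NaOH, H2O2
Reagents that add atoms: (E)-crotyldiisopinocampheylborane, made in the flask from trans-2-butene (C/C=C/C), C/C=C/CB([C@@H]1C[C@@H]2C[C@H]([C@H]1C)C2(C)C)[C@@H]1C[C@@H]2C[C@H]([C@H]1C)C2(C)C
Why: Brown crotylboration through a chair six-membered transition state, in which the (E)-crotyl group gives the anti adduct and the isopinocampheyl groups direct attack to the Si face, so that C3 should be set as S (the 2R carbinol is oxidised later).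

Step 8
Reactants: 10 homoallylic alcohol
Product: 11 2-O-benzyl ether of 10
Conditions: NaH, BnBr, TBAI (cat.), THF/DMF, 0 °C → rt
Reagents that add atoms: benzyl bromide, BrCc1ccccc1
Why: Williamson benzylation masks the C2 hydroxyl so that it can neither form a lactol with the C6 aldehyde nor displace the later C6 tosylate.

Step 9
Reactants: 11 benzyl ether
Product: 12 C6 aldehyde (vinyl group of 11 extended to CH2–CH2–CHO; 2R,3S)
Conditions: Rh(acac)(CO)2 (1 mol %), BiPhePhos (2 mol %), CO/H2 (1:1, 10 bar), toluene, 60 °C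
Reagents that add atoms: carbon monoxide, [C-]#[O+]
Why: Rhodium-catalysed hydroformylation of an α-branched terminal alkene, which with a bulky bisphosphite should give the linear aldehyde (new carbon C6) without alkene isomerisation, so C3 is not touched.

Step 10
Reactants: 12 C6 aldehyde
Product: 13 (6R,7S)-anti-homoallylic alcohol (C5–CH(OH)–CH(CH3)–CH=CH2)
Conditions: trans-2-butene, KOt-Bu, n-BuLi, THF, −78 → −45 °C; (−)-Ipc2BOMe, then BF3·OEt2, −78 °C; 12, −78 °C; NaOH, H2O2
Reagents that add atoms: (E)-crotyldiisopinocampheylborane, made in the flask from trans-2-butene (C/C=C/C), C/C=C/CB([C@@H]1C[C@@H]2C[C@H]([C@H]1C)C2(C)C)[C@@H]1C[C@@H]2C[C@H]([C@H]1C)C2(C)C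
Why: Second Brown crotylboration with the same reagent, whose anti addition on the Si face should set 6R (the future leaving group) and 7S in one step.

Step 11
Reactants: 13 homoallylic alcohol
Product: 14 (6R)-6-O-tosylate of 13
Conditions: TsCl, DMAP, pyridine, CH2Cl2, rt
Reagents that add atoms: p-toluenesulfonyl chloride, Cc1ccc(cc1)S(Cl)(=O)=O
Why: Sulfonylation of the only free hydroxyl installs, with retention, the leaving group of the key step.

Step 12
Reactants: 14 tosylate
Product: 15 C11 aldehyde (dioxolane of 14 hydrolysed)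
Conditions: PPTS (cat.), acetone/H2O, 60 °C
Reagents that add atoms: water, O
Why: Mild acid-catalysed acetal hydrolysis frees the aldehyde, and the secondary silyl ether, the benzyl ether and the tosylate should survive.

Step 13
Reactants: 15 C11 aldehyde
Product: 16 C11 homoallylic alcohol (both C11 epimers; diene for ring closure)
Conditions: allylmagnesium bromide, THF, −78 °C; aq NH4Cl
Reagents that add atoms: allylmagnesium bromide, C=CC[Mg]Br
Why: Grignard addition at low temperature adds C10 and C9 to the aldehyde faster than it can touch the secondary tosylate, and the configuration at C11 does not matter because it is oxidised in step 15.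

Step 14
Reactants: 16 diene
Product: 17 15-membered carbocycle C1–C15 fused to ring D (C8=C9 as E/Z mixture; 11-OH, 6-OTs, 2-OBn, 16-OTBS)
Conditions: Grubbs second-generation catalyst (10 mol %), CH2Cl2 (1 mM), 40 °C
Reagents that add atoms: none
Why: Ring-closing metathesis of the two terminal alkenes at high dilution closes the 15-membered ring at C8=C9 with loss of ethylene, and the alkene geometry is irrelevant.

Step 15
Reactants: 17 macrocyclic alcohol
Product: 19 macrocyclic (9E)-enone (C11=O, C9=C10), via deconjugated enone 18 (not isolated)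
Conditions: Dess–Martin periodinane, NaHCO3, CH2Cl2, 0 °C; filtration; then DBU (0.2 equiv), CH2Cl2, rt
Reagents that add atoms: none
Why: Dess–Martin oxidation of the only free hydroxyl and base-catalysed shift of the C8=C9 bond into conjugation give the enone, in which C10 is vinylic and C12 is therefore the only enolisable carbon next to C11.

Step 16
Reactants: 19 macrocyclic enone
Product: 21 diethyl 12-phosphonate of enone 19 (both C12 epimers), via phosphonite 20 (not isolated)
Conditions: LDA (1.1 equiv), THF, −78 °C; ClP(OEt)2, −78 → 0 °C; then air, 0 °C → rt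
Reagents that add atoms: diethyl chlorophosphite, CCOP(Cl)OCC; dioxygen (air), O=O
Why: Kinetic α′-deprotonation of the enone at C12 and C-phosphinylation of the enolate with the P(III) chloride, then oxidation to P(V) (a known way from ketone enolates to β-ketophosphonates), should place the phosphonate on C12 only.

Step 17
Reactants: 21 phosphonate enone
Product: 22 saturated 2-hydroxy-11-oxo-12-phosphonate 6-tosylate
Conditions: H2 (1 atm), Pd(OH)2/C, EtOAc/EtOH, rt
Reagents that add atoms: none
Why: Heterogeneous hydrogenation saturates the C9=C10 bond and hydrogenolyses the benzyl ether in one operation, while ketone, phosphonate, tosylate and silyl ether are inert.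

Step 18
Reactants: 22 hydroxy ketophosphonate
Product: 23 15-membered 2,11-dioxo-12-phosphonate 6-tosylate (3S,6R,7S,14S,15R,16R,18S)
Conditions: Dess–Martin periodinane, NaHCO3, CH2Cl2, 0 °C
Reagents that add atoms: none
Why: Buffered Dess–Martin oxidation should give the C2 ketone without epimerising the adjacent C3.

Step 19
Reactants: 23 macrocyclic diketo phosphonate tosylate
Product: 25 tetracyclic 11-ketone (16-O-TBS; 3S,6S,7S,10S), via tricyclic enone tosylate 24 (not isolated)
Conditions: KHMDS (1.05 equiv), 18-crown-6, THF, −78 → 40 °C; then −78 °C, KHMDS (1.3 equiv), −78 → 0 °C; aq NH4Cl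
Reagents that add atoms: none
Why: The first portion of KHMDS deprotonates only the β-ketophosphonate C12–H (several pKa units more acidic than any ketone α-H), and this enolate adds across the ring to the C2 ketone and loses diethyl phosphate (intramolecular Horner–Wadsworth–Emmons olefination), giving C2=C12; the second portion deprotonates C10, the only α-CH2 left on the C11 ketone of 24 (kinetic α′-deprotonation), and that enolate displaces the C6 tosylate, giving C6–C10. The closest known reaction types are the intramolecular Horner–Wadsworth–Emmons reaction of α-substituted β-ketophosphonates with ketones to tetrasubstituted cycloalkenes and the five-ring closure of keto tosylates bearing secondary sulfonates. Ring C closes by 6-exo-trig addition of C12 to the C2 carbonyl followed by syn-elimination (in a six-membered ring the alkene can only be endocyclic), ring A closes by 5-(enolexo)-exo-tet SN2, and ring B is never closed as such but is what is left of the 15-membered ring once both transannular bonds exist. C6 arises by inversion of the 6R tosylate and so becomes 6S with H-6 cis to H-7, and C10, being α to the C11 ketone, should be funnelled by enolate equilibration to the trans ring fusion in which C11 and C5 are trans on the cyclopentane. The step needs olefination at C12 rather than C10 and alkylation at C10 rather than at a γ-carbon, which the position of the phosphonate and the kinetic deprotonation secure, and it needs C3 to keep its configuration, which is secured because no base stronger than the phosphonate enolate is present while C2 is still a ketone.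

Step 20
Reactants: 25 tetracyclic ketone
Product: 26 16-O-TBS ether of the target
Conditions: Cp2TiMe2 (3 equiv), toluene/THF, 70 °C, dark
Reagents that add atoms: dimethyltitanocene, C[Ti](C)(C1C=CC=C1)C1C=CC=C1
Why: Petasis methylenation converts the hindered, enolisable C11 ketone into the exocyclic methylene under non-basic conditions, so C10 and C3 should not epimerise.

Step 21
Reactants: 26 silyl ether
Product: 27 target (3S,6S,7S,10S,14S,15R,16R,18S)
Conditions: TBAF, THF, 50 °C
Reagents that add atoms: none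
Why: Fluoride-mediated cleavage of the silyl ether frees the C16 hydroxyl and leaves the acid-sensitive 1,3-diene untouched.

**Compound list**

1 | 2-methylcyclopent-2-en-1-one | CC1=CCCC1=O | starting material
2 | [2-(1,3-dioxolan-2-yl)ethyl]magnesium bromide | Br[Mg]CCC1OCCO1 | starting material
3 | bromomagnesium enolate of the conjugate adduct (C14 configured as in 4) | CC1=C(O[Mg]Br)CC[C@@H]1CCC2OCCO2 | intermediate (not isolated)
4 | (2R,3S)-3-[2-(1,3-dioxolan-2-yl)ethyl]-2-methyl-2-(prop-2-en-1-yl)cyclopentan-1-one | C=CC[C@@]1(C)C(=O)CC[C@@H]1CCC2OCCO2 | intermediate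
5 | (4S,5R)-4-[2-(1,3-dioxolan-2-yl)ethyl]-5-methyl-5-(prop-2-en-1-yl)cyclopent-2-en-1-one | C=CC[C@@]1(C)C(=O)C=C[C@@H]1CCC2OCCO2 | intermediate
6 | (2R,3S,4S)-3-[2-(1,3-dioxolan-2-yl)ethyl]-2-methyl-4-(propan-2-yl)-2-(prop-2-en-1-yl)cyclopentan-1-one | C=CC[C@@]1(C)C(=O)C[C@@H](C(C)C)[C@@H]1CCC2OCCO2 | intermediate
7 | (1R,2R,3S,4S)-3-[2-(1,3-dioxolan-2-yl)ethyl]-2-methyl-4-(propan-2-yl)-2-(prop-2-en-1-yl)cyclopentan-1-ol | C=CC[C@@]1(C)[C@H](O)C[C@@H](C(C)C)[C@@H]1CCC2OCCO2 | intermediate
8 | tert-butyldimethylsilyl ether of 7 | C=CC[C@@]1(C)[C@H](O[Si](C)(C)C(C)(C)C)C[C@@H](C(C)C)[C@@H]1CCC2OCCO2 | intermediate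
9 | C2 aldehyde (C15–CH2–CHO; 14S,15R,16R,18S) | O=CC[C@@]1(C)[C@H](O[Si](C)(C)C(C)(C)C)C[C@@H](C(C)C)[C@@H]1CCC2OCCO2 | intermediate
10 | (2R,3S)-anti-homoallylic alcohol | C=C[C@H](C)[C@H](O)C[C@@]1(C)[C@H](O[Si](C)(C)C(C)(C)C)C[C@@H](C(C)C)[C@@H]1CCC2OCCO2 | intermediate
11 | 2-O-benzyl ether of 10 | C=C[C@H](C)[C@H](OCc3ccccc3)C[C@@]1(C)[C@H](O[Si](C)(C)C(C)(C)C)C[C@@H](C(C)C)[C@@H]1CCC2OCCO2 | intermediate
12 | C6 aldehyde (2R,3S) | O=CCC[C@H](C)[C@H](OCc3ccccc3)C[C@@]1(C)[C@H](O[Si](C)(C)C(C)(C)C)C[C@@H](C(C)C)[C@@H]1CCC2OCCO2 | intermediate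
13 | (6R,7S)-anti-homoallylic alcohol | C=C[C@H](C)[C@H](O)CC[C@H](C)[C@H](OCc3ccccc3)C[C@@]1(C)[C@H](O[Si](C)(C)C(C)(C)C)C[C@@H](C(C)C)[C@@H]1CCC2OCCO2 | intermediate
14 | (6R)-6-O-tosylate of 13 | C=C[C@H](C)[C@H](OS(=O)(=O)c4ccc(C)cc4)CC[C@H](C)[C@H](OCc3ccccc3)C[C@@]1(C)[C@H](O[Si](C)(C)C(C)(C)C)C[C@@H](C(C)C)[C@@H]1CCC2OCCO2 | intermediate
15 | C11 aldehyde | C=C[C@H](C)[C@H](OS(=O)(=O)c4ccc(C)cc4)CC[C@H](C)[C@H](OCc3ccccc3)C[C@@]1(C)[C@H](O[Si](C)(C)C(C)(C)C)C[C@@H](C(C)C)[C@@H]1CCC=O | intermediate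
16 | C11 homoallylic alcohol, both C11 epimers (ring-closure diene) | C=C[C@H](C)[C@H](OS(=O)(=O)c4ccc(C)cc4)CC[C@H](C)[C@H](OCc3ccccc3)C[C@@]1(C)[C@H](O[Si](C)(C)C(C)(C)C)C[C@@H](C(C)C)[C@@H]1CCC(O)CC=C | intermediate
17 | 15-membered carbocycle with C8=C9 (E/Z), 11-OH, 6-OTs, 2-OBn, 16-OTBS | C1[C@@]2(C)[C@H](O[Si](C)(C)C(C)(C)C)C[C@@H](C(C)C)[C@@H]2CCC(O)CC=C[C@H](C)[C@H](OS(=O)(=O)c3ccc(C)cc3)CC[C@H](C)[C@@H]1OCc4ccccc4 | intermediate
18 | deconjugated macrocyclic enone (C11=O, C8=C9) | C1[C@@]2(C)[C@H](O[Si](C)(C)C(C)(C)C)C[C@@H](C(C)C)[C@@H]2CCC(=O)CC=C[C@H](C)[C@H](OS(=O)(=O)c3ccc(C)cc3)CC[C@H](C)[C@@H]1OCc4ccccc4 | intermediate (not isolated)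
19 | macrocyclic (9E)-enone (C11=O, C9=C10) | C1[C@@]2(C)[C@H](O[Si](C)(C)C(C)(C)C)C[C@@H](C(C)C)[C@@H]2CCC(=O)/C=C/C[C@H](C)[C@H](OS(=O)(=O)c3ccc(C)cc3)CC[C@H](C)[C@@H]1OCc4ccccc4 | intermediate
20 | 12-(diethoxyphosphanyl) enone (phosphonite) | C1[C@@]2(C)[C@H](O[Si](C)(C)C(C)(C)C)C[C@@H](C(C)C)[C@@H]2CC(P(OCC)OCC)C(=O)/C=C/C[C@H](C)[C@H](OS(=O)(=O)c3ccc(C)cc3)CC[C@H](C)[C@@H]1OCc4ccccc4 | intermediate (not isolated)
21 | diethyl 12-phosphonate of enone 19 (both C12 epimers) | C1[C@@]2(C)[C@H](O[Si](C)(C)C(C)(C)C)C[C@@H](C(C)C)[C@@H]2CC(P(=O)(OCC)OCC)C(=O)/C=C/C[C@H](C)[C@H](OS(=O)(=O)c3ccc(C)cc3)CC[C@H](C)[C@@H]1OCc4ccccc4 | intermediate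
22 | saturated 2-hydroxy-11-oxo-12-phosphonate 6-tosylate | C1[C@@]2(C)[C@H](O[Si](C)(C)C(C)(C)C)C[C@@H](C(C)C)[C@@H]2CC(P(=O)(OCC)OCC)C(=O)CCC[C@H](C)[C@H](OS(=O)(=O)c3ccc(C)cc3)CC[C@H](C)[C@@H]1O | intermediate
23 | 15-membered 2,11-dioxo-12-phosphonate 6-tosylate (key-step precursor) | C1[C@@]2(C)[C@H](O[Si](C)(C)C(C)(C)C)C[C@@H](C(C)C)[C@@H]2CC(P(=O)(OCC)OCC)C(=O)CCC[C@H](C)[C@H](OS(=O)(=O)c3ccc(C)cc3)CC[C@H](C)C1=O | intermediate
24 | tricyclic enone tosylate (rings C and D plus an 11-membered ring; 6R) | O=C1C2=C(C[C@@]3(C)[C@H](O[Si](C)(C)C(C)(C)C)C[C@@H](C(C)C)[C@@H]3C2)[C@@H](C)CC[C@@H](OS(=O)(=O)c4ccc(C)cc4)[C@@H](C)CCC1 | intermediate (not isolated)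
25 | tetracyclic 11-ketone, 16-O-TBS | O=C1C2=C(C[C@@]3(C)[C@H](O[Si](C)(C)C(C)(C)C)C[C@@H](C(C)C)[C@@H]3C2)[C@@H](C)CC[C@@H]2[C@@H]1CC[C@@H]2C | intermediate
26 | 16-O-TBS ether of the target | C=C1C2=C(C[C@@]3(C)[C@H](O[Si](C)(C)C(C)(C)C)C[C@@H](C(C)C)[C@@H]3C2)[C@@H](C)CC[C@@H]2[C@@H]1CC[C@@H]2C | intermediate
27 | CNP0544018.1 (3S,6S,7S,10S,14S,15R,16R,18S) | C=C1C2=C(C[C@@]3(C)[C@H](O)C[C@@H](C(C)C)[C@@H]3C2)[C@@H](C)CC[C@@H]2[C@@H]1CC[C@@H]2C | target

**Count and risks**

Total step count: 21. Longest linear sequence: 21 steps (from 1).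

Step 19. The phosphonate enolate may displace or eliminate the C6 tosylate before it has olefinated the hindered C2 ketone, or the ring-A alkylation may stall. The fallback separates the two bond formations and makes the C6–C10 bond before the C2 ketone exists. It sets out from 21: conjugate reduction of the enone with Stryker's reagent, which keeps the benzyl ether, should give the saturated ketophosphonate benzyl ether F1. Its dianion (NaH, then n-BuLi, THF, −78 → 0 °C) should alkylate at the γ-carbon C10 with the C6 tosylate to give the ring-A-closed ketophosphonate F2. Hydrogenolysis (H2, Pd(OH)2/C) should give the C2 alcohol F3, and Dess–Martin oxidation the C2 ketone F4. An intramolecular Horner–Wadsworth–Emmons reaction (K2CO3, 18-crown-6, toluene, 60 °C), now with no leaving group in the molecule, comes back to the route at 25.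

Step 16. The cross-conjugated enolate may be phosphinylated on oxygen instead of carbon, or conversion may stop through proton transfer from the more acidic product to unreacted enolate. The fallback forms the C–P bond by a Michaelis–Arbuzov reaction instead. It sets out from 19: LDA and TMSCl should give the silyl dienol ether F5, N-iodosuccinimide the 12-iodo enone F6, and warming with triethyl phosphite comes back to the route at 21.

Step 4. Facial selectivity may be poor because catalyst control works against the steric bias of the 2,2-disubstituted cyclopentanone. The fallback uses substrate control followed by inversion. It sets out from 6: L-Selectride, attacking from the face of the smaller C15 methyl, should give the C16-epimeric alcohol F7. Mitsunobu inversion (4-nitrobenzoic acid, PPh3, DIAD) should give the 16R 4-nitrobenzoate F8, and methanolysis (K2CO3, MeOH) comes back to the route at 7.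

**Further compounds**

F1 | step 19 | saturated 2-O-benzyl 11-oxo-12-phosphonate 6-tosylate (21 with C9–C10 reduced) | C1[C@@]2(C)[C@H](O[Si](C)(C)C(C)(C)C)C[C@@H](C(C)C)[C@@H]2CC(P(=O)(OCC)OCC)C(=O)CCC[C@H](C)[C@H](OS(=O)(=O)c3ccc(C)cc3)CC[C@H](C)[C@@H]1OCc4ccccc4
F2 | step 19 | ring-A-closed 2-O-benzyl 11-oxo-12-phosphonate (C6–C10 formed; 6S,10S) | C1[C@@]2(C)[C@H](O[Si](C)(C)C(C)(C)C)C[C@@H](C(C)C)[C@@H]2CC(P(=O)(OCC)OCC)C(=O)[C@H]3CC[C@H](C)[C@@H]3CC[C@H](C)[C@@H]1OCc4ccccc4
F3 | step 19 | 2-hydroxy analogue of F2 | C1[C@@]2(C)[C@H](O[Si](C)(C)C(C)(C)C)C[C@@H](C(C)C)[C@@H]2CC(P(=O)(OCC)OCC)C(=O)[C@H]3CC[C@H](C)[C@@H]3CC[C@H](C)[C@@H]1O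
F4 | step 19 | 2-oxo analogue of F2 | C1[C@@]2(C)[C@H](O[Si](C)(C)C(C)(C)C)C[C@@H](C(C)C)[C@@H]2CC(P(=O)(OCC)OCC)C(=O)[C@H]3CC[C@H](C)[C@@H]3CC[C@H](C)C1=O
F5 | step 16 | 11-trimethylsilyloxy 9,11-diene (silyl dienol ether of 19) | C1[C@@]2(C)[C@H](O[Si](C)(C)C(C)(C)C)C[C@@H](C(C)C)[C@@H]2CC=C(O[Si](C)(C)C)/C=C/C[C@H](C)[C@H](OS(=O)(=O)c3ccc(C)cc3)CC[C@H](C)[C@@H]1OCc4ccccc4
F6 | step 16 | 12-iodo derivative of enone 19 | C1[C@@]2(C)[C@H](O[Si](C)(C)C(C)(C)C)C[C@@H](C(C)C)[C@@H]2CC(I)C(=O)/C=C/C[C@H](C)[C@H](OS(=O)(=O)c3ccc(C)cc3)CC[C@H](C)[C@@H]1OCc4ccccc4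
F7 | step 4 | (1S,2R,3S,4S)-alcohol, the C16 epimer of 7 | C=CC[C@@]1(C)[C@@H](O)C[C@@H](C(C)C)[C@@H]1CCC2OCCO2
F8 | step 4 | 4-nitrobenzoate of 7 (16R) | C=CC[C@@]1(C)[C@H](OC(=O)c3ccc(cc3)[N+](=O)[O-])C[C@@H](C(C)C)[C@@H]1CCC2OCCO2
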